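**Retrosynthetic overview**

1. Feature (abietane numbering: ring A = C1–C5/C10, ring B = C5–C10, ring C = C8, C9, C11–C14; C20 = lactone carbonyl on C10; β = face of C19 and C20): the lactone oxygen on C7 lies 1,4 to the quaternary C10 across ring B, so C20(=O)–O–C7 together with a C5=C6 double bond is an allyl ester whose [3,3] shift makes the hindered C5–C10 bond.
2. Endgame: quinone from the 11,12,14-trimethoxyarene with (NH4)2Ce(NO3)6; ring A by ring-closing metathesis of a C10 allyl and a C4 vinyl group; 6α-OH and the 7β,20-lactone by α-epoxidation of a 6,7-alkene and opening at C7 by the C20 acid.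
3. Key disconnection: Ireland–Claisen rearrangement of a 1-alkenyl-4-allylisochroman-3-one to a 1,2-dihydronaphthalene-1-carboxylic acid (forms C5–C10 and ring B, relays C7 to C5 and C10).
4. The isochromanone comes from a 2-formylarylacetate (from 1,2,4-trimethoxybenzene) and an (S)-enyne carrying C4 (Sharpless epoxidation, then 1,2-shift of a siloxymethyl group) by catalytic asymmetric alkenylzinc addition (sets C7), lactonisation and C10 allylation.
5. Ring order: ring C (arene, quinone at the end) → isochromanone lactone → ring B (key step) → bridging 20,7-lactone → ring A.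

Key step: step 13

Remark on the chemistry: the C19 oxygen is carried as a tert-butyldimethylsilyl ether, which the synthesis of the C4 fragment delivers directly and the last step removes. Compound 26 is drawn as the trans C7/C10 isomer expected from the alkylation; its C10 epimer serves equally, because C10 is planarised in step 13. If step 17 cleaves some of the silyl ether, that material converges in step 18.

**Route**

Step 1
Reactants: 1 1,2,4-trimethoxybenzene
Product: 3 2-(2,3,6-trimethoxyphenyl)propan-2-ol, via aryllithium 2 (not isolated)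
Conditions: n-BuLi, THF, 0 °C; acetone, −78 °C → rt
Reagents that add atoms: acetone, CC(C)=O
Why: Directed ortho-metalation removes the ring proton flanked by two methoxy groups (the future C13), and 1,2-addition of the aryllithium to acetone brings in the three isopropyl carbons.

Step 2
Reactants: 3 2-(2,3,6-trimethoxyphenyl)propan-2-ol
Product: 4 1,2,4-trimethoxy-3-(propan-2-yl)benzene
Conditions: Et3SiH, CF3CO2H, CH2Cl2, 0 °C → rt
Reagents that add atoms: none
Why: Ionic hydrogenation: the acid ionises the tertiary benzylic alcohol and the silane delivers hydride to the cation (any isopropenyl arene formed by elimination re-enters the same cation).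

Step 3
Reactants: 4 1,2,4-trimethoxy-3-(propan-2-yl)benzene
Product: 6 2,4,5-trimethoxy-3-(propan-2-yl)benzaldehyde, via iminium chloride 5 (not isolated)
Conditions: POCl3, DMF, 0 → 75 °C; aq. NaOAc
Reagents that add atoms: N,N-dimethylformamide, CN(C)C=O; water, O
Why: Vilsmeier–Haack formylation should take the free position that is ortho to one methoxy group and para to another (the future C8) rather than the position activated by a single ortho methoxy group.

Step 4
Reactants: 6 2,4,5-trimethoxy-3-(propan-2-yl)benzaldehyde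
Product: 10 2,4,5-trimethoxy-6-methyl-3-(propan-2-yl)benzaldehyde, via piperazine hemiaminal 7 (not isolated), via lithiated hemiaminal 8 (not isolated), via methylated hemiaminal 9 (not isolated)
Conditions: LiN(CH2CH2)2NCH3 (lithium 4-methylpiperazin-1-ide, from N-methylpiperazine and n-BuLi), THF, −20 °C; n-BuLi (3 equiv), TMEDA, −20 °C; CH3I, −78 °C → rt; H2O
Reagents that add atoms: iodomethane, CI
Why: Comins in situ protection of the aldehyde as its lithium α-(4-methylpiperazinyl) alkoxide masks the carbonyl group; the only free ring position lies between this group and a methoxy group, so directed ortho-lithiation is unambiguous, and methylation there introduces the carbon that becomes C10 before water collapses the hemiaminal.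

Step 5
Reactants: 10 2,4,5-trimethoxy-6-methyl-3-(propan-2-yl)benzaldehyde
Product: 13 [2-formyl-3,5,6-trimethoxy-4-(propan-2-yl)phenyl]acetic acid, via diamine hemiaminal 11 (not isolated), via benzyllithium 12 (not isolated)
Conditions: LiN(CH3)CH2CH2N(CH3)2, THF, −20 °C; n-BuLi (1.3 equiv), −20 °C; CO2, −78 °C; aq. HCl to pH 3
Reagents that add atoms: carbon dioxide, O=C=O
Why: The aldehyde is protected afresh as the α-amino alkoxide of the chelating diamine amide, whose side arm holds the base at the ortho methyl group of a ring that carries no hydrogen any more, so lateral (benzylic) lithiation follows and carboxylation brings in C20; acidic work-up frees the aldehyde.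

Step 6
Reactants: 13 [2-formyl-3,5,6-trimethoxy-4-(propan-2-yl)phenyl]acetic acid
Product: 14 methyl [2-formyl-3,5,6-trimethoxy-4-(propan-2-yl)phenyl]acetate
Conditions: CH3I, KHCO3, DMF, rt
Reagents that add atoms: iodomethane, CI
Why: SN2 O-methylation of the carboxylate under bicarbonate conditions that neither enolise the arylacetate nor touch the aldehyde.

Step 7
Reactants: 15 (2E)-3-methylpent-2-en-4-yn-1-ol
Product: 16 [(2S,3S)-3-ethynyl-3-methyloxiran-2-yl]methanol
Conditions: Ti(OCH(CH3)2)4 (10 mol%), L-(+)-diisopropyl tartrate (12 mol%), t-BuOOH, 4 Å molecular sieves, CH2Cl2, −20 °C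
Reagents that add atoms: tert-butyl hydroperoxide, CC(C)(C)OO
Why: Sharpless asymmetric epoxidation; by the established facial rule the L-(+)-tartrate catalyst should give the (2S,3S)-epoxide from this E-trisubstituted allylic alcohol, the same sense as for geraniol.

Step 8
Reactants: 16 [(2S,3S)-3-ethynyl-3-methyloxiran-2-yl]methanol
Product: 17 tert-butyl{[(2S,3S)-3-ethynyl-3-methyloxiran-2-yl]methoxy}dimethylsilane
Conditions: t-BuMe2SiCl, imidazole, CH2Cl2, 0 °C → rt
Reagents that add atoms: tert-butyldimethylsilyl chloride, CC(C)(C)[Si](C)(C)Cl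
Why: Routine silylation of the primary alcohol, which makes the hydroxymethyl group the migrating group of step 9 and the protected C19 oxygen.

Step 9
Reactants: 17 tert-butyl{[(2S,3S)-3-ethynyl-3-methyloxiran-2-yl]methoxy}dimethylsilane
Product: 18 (2S)-2-({[tert-butyl(dimethyl)silyl]oxy}methyl)-2-methylbut-3-ynal
Conditions: methylaluminium bis(4-bromo-2,6-di-tert-butylphenoxide) (2 equiv; from Al(CH3)3 and 2 equiv of the phenol), CH2Cl2, −78 °C
Reagents that add atoms: none
Why: Yamamoto rearrangement of a 2,3-epoxy silyl ether: the bulky aluminium Lewis acid opens the epoxide at the tertiary propargylic carbon and the siloxymethyl group migrates anti to the departing oxygen, so the epoxide configuration passes with inversion to the quaternary carbon (future C4, S).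

Step 10
Reactants: 18 (2S)-2-({[tert-butyl(dimethyl)silyl]oxy}methyl)-2-methylbut-3-ynal
Product: 19 tert-butyl{[(2S)-2-ethynyl-2-methylbut-3-en-1-yl]oxy}dimethylsilane
Conditions: Ph3PCH3Br, KN(Si(CH3)3)2, THF, 0 °C
Reagents that add atoms: methylidenetriphenylphosphorane (from methyltriphenylphosphonium bromide), C=P(c1ccccc1)(c1ccccc1)c1ccccc1
Why: Wittig methylenation of an aldehyde without α-hydrogen (no epimerisation, no β-elimination of the silyloxy group) gives the vinyl group that becomes C3.

Step 11
Reactants: 19 tert-butyl{[(2S)-2-ethynyl-2-methylbut-3-en-1-yl]oxy}dimethylsilane; 14 methyl [2-formyl-3,5,6-trimethoxy-4-(propan-2-yl)phenyl]acetate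
Product: 23 (1S)-1-[(1E,3S)-3-({[tert-butyl(dimethyl)silyl]oxy}methyl)-3-methylpenta-1,4-dien-1-yl]-5,6,8-trimethoxy-7-(propan-2-yl)isochroman-3-one, via alkenylborane 20 (not isolated), via alkenylzinc 21 (not isolated), via zinc alkoxide 22 (not isolated)
Conditions: HB(C6H11)2 (from BH3·S(CH3)2 and cyclohexene), PhMe, 0 °C → rt; Zn(CH3)2, −78 °C; (2S)-(−)-3-exo-morpholinoisoborneol (5 mol%); 14, −20 → 0 °C; then 40 °C
Reagents that add atoms: none
Why: Oppolzer-type sequence: anti-Markovnikov syn-hydroboration of the terminal alkyne (expected to be faster than that of the neopentyl vinyl group), boron-to-zinc transmetalation, and amino alcohol-catalysed addition of the E-alkenylzinc to the Si face of the aldehyde, which sets C7 as S under catalyst control; the zinc alkoxide then lactonises onto the neighbouring methyl ester.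

Step 12
Reactants: 23 the isochromanone of step 11; 24 allyl bromide
Product: 26 (1S,4S)-4-allyl-1-[(1E,3S)-3-({[tert-butyl(dimethyl)silyl]oxy}methyl)-3-methylpenta-1,4-dien-1-yl]-5,6,8-trimethoxy-7-(propan-2-yl)isochroman-3-one, via lithium enolate 25 (not isolated)
Conditions: LiN(Si(CH3)3)2, THF, −78 °C; allyl bromide, −78 → −30 °C
Reagents that add atoms: allyl bromide, C=CCBr
Why: Alkylation of the benzylic lactone enolate, expected anti to the pseudo-axial C7 substituent; the new C10 centre is of no consequence because step 13 planarises it.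

Step 13
Reactants: 26 the 1-alkenyl-4-allylisochroman-3-one of step 12
Product: 29 (1R,2S)-1-allyl-2-[(2S)-1-{[tert-butyl(dimethyl)silyl]oxy}-2-methylbut-3-en-2-yl]-5,7,8-trimethoxy-6-(propan-2-yl)-1,2-dihydronaphthalene-1-carboxylic acid, via silyl ketene acetal 27 (not isolated), via silyl ester 28 (not isolated)
Conditions: LiN(CH(CH3)2)2, (CH3)3SiCl/N(C2H5)3, THF, −78 °C; then PhMe, 60–80 °C; aq. citric acid
Reagents that add atoms: none
Why: LiN(CH(CH3)2)2 removes the C10 proton of 26 in the presence of chlorotrimethylsilane, so the enolate is trapped on oxygen as the cyclic silyl ketene acetal 27, which on warming undergoes a suprafacial Ireland–Claisen [3,3] shift across C10=C20–O–C7–C6=C5 (O–C7 breaks, C5–C10 forms) to silyl ester 28, hydrolysed at silicon to 29 on work-up. The closest known reaction type is the Ireland–Claisen ring contraction of 6-alkenyl δ-lactones to cyclohex-3-enecarboxylic acids; here the two ring atoms between the carbinol carbon and the α-carbon are the arene carbons C8 and C9. Ring B is closed by this transannular ring contraction: the six-membered lactone becomes the six-membered carbocycle C5–C6=C7–C8–C9–C10, and because C7 and C10 are held together through the C8–C9 bond the six reacting atoms can only pass through a boat. C10 is controlled by the ring, since C5 has to arrive on the face of the ketene acetal on which the alkenyl group stands, which leaves C20 on the face the oxygen departs from (β) and the allyl group equatorial; C5 is controlled by the E geometry of C5=C6, which in this boat puts H5 on the face opposite C20 (α) and the C4 substituent outward, the trans A/B relationship. The step needs complete relay of the C7 configuration to C5 and C10 and O-silylation in preference to C-silylation or ketene-type fragmentation; the enforced boat, the ring-fixed ketene acetal geometry, the geometrically pure E-alkene from hydroboration and the internal silyl quench at −78 °C provide for this, and the temperature is held at or below 80 °C so that the 1,5-diene of the product (C7=C6–C5–C4–CH=CH2) does not undergo a Cope shift.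

Step 14
Reactants: 29 the dihydronaphthalene carboxylic acid of step 13
Product: 31 bridged 6α-hydroxy-20,7β-lactone that keeps the C10 allyl group and the C4 methyl/vinyl/silyloxymethyl groups, via epoxy acid 30 (not isolated)
Conditions: mCPBA, NaHCO3, CH2Cl2, 0 °C → rt
Reagents that add atoms: 3-chloroperoxybenzoic acid, OOC(=O)c1cccc(Cl)c1
Why: Prilezhaev epoxidation of the electron-rich styrene-type 6,7-alkene (far more nucleophilic than the two monosubstituted alkenes) from the α face, opposite the pseudo-axial C20 carboxyl group, followed by intramolecular opening of the epoxide at the benzylic C7 by the carboxylate with inversion, which sets C6 (α-OH) and C7 (β-O) and closes the six-membered bridging lactone.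

Step 15
Reactants: 31 the bridged hydroxy lactone of step 14
Product: 32 19-(tert-butyldimethylsilyloxy)-6α-hydroxy-11,12,14-trimethoxyabieta-2,8,11,13-tetraen-20,7β-olide
Conditions: second-generation Grubbs catalyst RuCl2(=CHPh)(PCy3)(H2IMes) (5 mol%), CH2Cl2, 40 °C
Reagents that add atoms: none
Why: Ring-closing olefin metathesis of the C10 allyl and C4 vinyl groups closes ring A as a cyclohexene with loss of ethene; no stereocentre is formed.

Step 16
Reactants: 32 the ring A cyclohexene of step 15
Product: 33 19-(tert-butyldimethylsilyloxy)-6α-hydroxy-11,12,14-trimethoxyabieta-8,11,13-trien-20,7β-olide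
Conditions: H2 (1 atm), Pt on carbon, EtOAc, rt
Reagents that add atoms: none
Why: Heterogeneous hydrogenation of the disubstituted C2=C3 alkene; platinum instead of palladium is chosen to spare the benzylic C7–O bond of the lactone.

Step 17
Reactants: 33 the saturated trimethoxy lactone of step 16
Product: 34 19-(tert-butyldimethylsilyloxy)-6α-hydroxy-12-methoxy-11,14-dioxoabieta-8,12-dien-20,7β-olide
Conditions: (NH4)2Ce(NO3)6, CH3CN/H2O, 0 °C
Reagents that add atoms: water, O
Why: Oxidative demethylation of the para-related C11 and C14 methyl ethers (two one-electron oxidations, water as oxygen source) gives the 12-methoxy-1,4-benzoquinone.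

Step 18
Reactants: 34 the methoxyquinone of step 17
Product: 35 6α,12,19-trihydroxy-11,14-dioxoabieta-8,12-dien-20,7β-olide (CNP0339604.1)
Conditions: 2 M aq. HCl, THF, 45 °C
Reagents that add atoms: water, O
Why: Acid-catalysed addition–elimination hydrolysis of the vinylogous methyl ester at C12 with concurrent hydrolysis of the primary silyl ether, while the quinone-deactivated C7 and the lactone are left alone.

**Compound list**

1 | 1,2,4-trimethoxybenzene | COc1ccc(OC)c(OC)c1 | starting material
2 | (2,3,6-trimethoxyphenyl)lithium | [Li]c1c(OC)ccc(OC)c1OC | intermediate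
3 | 2-(2,3,6-trimethoxyphenyl)propan-2-ol | COc1ccc(OC)c(C(C)(C)O)c1OC | intermediate
4 | 1,2,4-trimethoxy-3-(propan-2-yl)benzene | COc1ccc(OC)c(C(C)C)c1OC | intermediate
5 | N,N-dimethyl[2,4,5-trimethoxy-3-(propan-2-yl)phenyl]methaniminium chloride | COc1cc(C=[N+](C)C)c(OC)c(C(C)C)c1OC.[Cl-] | intermediate
6 | 2,4,5-trimethoxy-3-(propan-2-yl)benzaldehyde | COc1cc(C=O)c(OC)c(C(C)C)c1OC | intermediate
7 | lithium α-(4-methylpiperazin-1-yl) alkoxide of 6 | COc1cc(C(O[Li])N2CCN(C)CC2)c(OC)c(C(C)C)c1OC | intermediate
8 | ortho-lithiated α-(4-methylpiperazin-1-yl) alkoxide | COc1c([Li])c(C(O[Li])N2CCN(C)CC2)c(OC)c(C(C)C)c1OC | intermediate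
9 | lithium α-(4-methylpiperazin-1-yl) alkoxide of 10 | COc1c(C)c(C(O[Li])N2CCN(C)CC2)c(OC)c(C(C)C)c1OC | intermediate
10 | 2,4,5-trimethoxy-6-methyl-3-(propan-2-yl)benzaldehyde | COc1c(C)c(C=O)c(OC)c(C(C)C)c1OC | intermediate
11 | lithium α-{[2-(dimethylamino)ethyl](methyl)amino} alkoxide of 10 | COc1c(C)c(C(O[Li])N(C)CCN(C)C)c(OC)c(C(C)C)c1OC | intermediate
12 | laterally lithiated α-amino alkoxide | COc1c(C[Li])c(C(O[Li])N(C)CCN(C)C)c(OC)c(C(C)C)c1OC | intermediate
13 | [2-formyl-3,5,6-trimethoxy-4-(propan-2-yl)phenyl]acetic acid | COc1c(CC(=O)O)c(C=O)c(OC)c(C(C)C)c1OC | intermediate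
14 | methyl [2-formyl-3,5,6-trimethoxy-4-(propan-2-yl)phenyl]acetate | COc1c(CC(=O)OC)c(C=O)c(OC)c(C(C)C)c1OC | intermediate
15 | (2E)-3-methylpent-2-en-4-yn-1-ol | C#C/C(C)=C/CO | starting material
16 | [(2S,3S)-3-ethynyl-3-methyloxiran-2-yl]methanol | OC[C@@H]1O[C@@]1(C)C#C | intermediate
17 | tert-butyl{[(2S,3S)-3-ethynyl-3-methyloxiran-2-yl]methoxy}dimethylsilane | CC(C)(C)[Si](C)(C)OC[C@@H]1O[C@@]1(C)C#C | intermediate
18 | (2S)-2-({[tert-butyl(dimethyl)silyl]oxy}methyl)-2-methylbut-3-ynal | O=C[C@@](C)(C#C)CO[Si](C)(C)C(C)(C)C | intermediate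
19 | tert-butyl{[(2S)-2-ethynyl-2-methylbut-3-en-1-yl]oxy}dimethylsilane | C=C[C@@](C)(C#C)CO[Si](C)(C)C(C)(C)C | intermediate
20 | (E)-alkenyl(dicyclohexyl)borane from 19 | C=C[C@@](C)(/C=C/B(C1CCCCC1)C1CCCCC1)CO[Si](C)(C)C(C)(C)C | intermediate
21 | (E)-alkenyl(methyl)zinc from 20 | C=C[C@@](C)(/C=C/[Zn]C)CO[Si](C)(C)C(C)(C)C | intermediate
22 | methylzinc alkoxide of the (S)-hydroxy ester | CC(C)c1c(OC)c(OC)c(CC(=O)OC)c(c1OC)[C@@H](O[Zn]C)/C=C/[C@@](C)(CO[Si](C)(C)C(C)(C)C)C=C | intermediate
23 | (1S)-1-[(1E,3S)-3-({[tert-butyl(dimethyl)silyl]oxy}methyl)-3-methylpenta-1,4-dien-1-yl]-5,6,8-trimethoxy-7-(propan-2-yl)isochroman-3-one | CC(C)c1c(OC)c(OC)c2c(c1OC)[C@@H](OC(=O)C2)/C=C/[C@@](C)(CO[Si](C)(C)C(C)(C)C)C=C | intermediate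
24 | allyl bromide | C=CCBr | starting material
25 | lithium enolate of 23 | CC(C)c1c(OC)c(OC)c2c(c1OC)[C@@H](OC(O[Li])=C2)/C=C/[C@@](C)(CO[Si](C)(C)C(C)(C)C)C=C | intermediate
26 | (1S,4S)-4-allyl derivative of 23 (Claisen precursor) | CC(C)c1c(OC)c(OC)c2c(c1OC)[C@@H](OC(=O)[C@H]2CC=C)/C=C/[C@@](C)(CO[Si](C)(C)C(C)(C)C)C=C | intermediate
27 | trimethylsilyl ketene acetal of 26 | CC(C)c1c(OC)c(OC)c2c(c1OC)[C@@H](OC(O[Si](C)(C)C)=C2CC=C)/C=C/[C@@](C)(CO[Si](C)(C)C(C)(C)C)C=C | intermediate
28 | trimethylsilyl ester of 29 | CC(C)c1c(OC)c(OC)c2c(c1OC)C=C[C@@H]([C@@](C)(CO[Si](C)(C)C(C)(C)C)C=C)[C@@]2(CC=C)C(=O)O[Si](C)(C)C | intermediate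
29 | (1R,2S)-1-allyl-2-[(2S)-1-{[tert-butyl(dimethyl)silyl]oxy}-2-methylbut-3-en-2-yl]-5,7,8-trimethoxy-6-(propan-2-yl)-1,2-dihydronaphthalene-1-carboxylic acid | CC(C)c1c(OC)c(OC)c2c(c1OC)C=C[C@@H]([C@@](C)(CO[Si](C)(C)C(C)(C)C)C=C)[C@@]2(CC=C)C(=O)O | intermediate
30 | 6α,7α-epoxide of 29 | CC(C)c1c(OC)c(OC)c2c(c1OC)[C@@H]1O[C@@H]1[C@@H]([C@@](C)(CO[Si](C)(C)C(C)(C)C)C=C)[C@@]2(CC=C)C(=O)O | intermediate
31 | bridged 6α-hydroxy-7β,20-lactone with C10 allyl and C4 vinyl | CC(C)c1c(OC)c(OC)c2c(c1OC)[C@H]1OC(=O)[C@]2(CC=C)[C@@H]([C@H]1O)[C@@](C)(CO[Si](C)(C)C(C)(C)C)C=C | intermediate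
32 | 19-(tert-butyldimethylsilyloxy)-6α-hydroxy-11,12,14-trimethoxyabieta-2,8,11,13-tetraen-20,7β-olide | CC(C)c1c(OC)c(OC)c2c(c1OC)[C@H]1OC(=O)[C@@]23CC=C[C@](C)(CO[Si](C)(C)C(C)(C)C)[C@@H]3[C@H]1O | intermediate
33 | 19-(tert-butyldimethylsilyloxy)-6α-hydroxy-11,12,14-trimethoxyabieta-8,11,13-trien-20,7β-olide | CC(C)c1c(OC)c(OC)c2c(c1OC)[C@H]1OC(=O)[C@@]23CCC[C@](C)(CO[Si](C)(C)C(C)(C)C)[C@@H]3[C@H]1O | intermediate
34 | 19-(tert-butyldimethylsilyloxy)-6α-hydroxy-12-methoxy-11,14-dioxoabieta-8,12-dien-20,7β-olide | CC(C)C1=C(OC)C(=O)C2=C(C1=O)[C@H]1OC(=O)[C@@]23CCC[C@](C)(CO[Si](C)(C)C(C)(C)C)[C@@H]3[C@H]1O | intermediate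
35 | 6α,12,19-trihydroxy-11,14-dioxoabieta-8,12-dien-20,7β-olide (CNP0339604.1) | CC(C)C1=C(O)C(=O)C2=C(C1=O)[C@H]1OC(=O)[C@@]23CCC[C@](C)(CO)[C@@H]3[C@H]1O | target

**Summary**

Total step count: 18. Longest linear sequence: 14 steps (steps 1–6, then 11–18); the C4 fragment (steps 7–10) joins at step 11.

**Steps most likely to fail**

Step 13. The [3,3] shift has to join the fully substituted ketene acetal carbon C10 to C5, which is flanked by the quaternary C4. If this bond formation is too slow, the enolate may instead fragment towards a ketene, be silylated on carbon, or, on forcing, the product may undergo a Cope shift. The fallback sets out from 23 and builds the C10 quaternary centre by alkylation instead of by the rearrangement. Lactone 23, which has a CH2 at C10, is converted under the conditions of step 13 into the less hindered trimethylsilyl ketene acetal F1. This rearranges through the same boat to the trimethylsilyl ester F2, and aqueous work-up gives the (1R,2R)-1,2-dihydronaphthalene-1-carboxylic acid F3, which carries hydrogen at C10. Double deprotonation of F3 with LiN(CH(CH3)2)2 (2.2 equiv, THF, −78 → 0 °C) and C-allylation with allyl bromide 24 should occur anti to the bulky C4-bearing substituent on C5. This places the allyl group α and C20 β, and the route is rejoined at 29.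

Step 14. The epoxidation may show poor facial selectivity (a β-epoxide would end as the 6β-alcohol). The ring-opened benzylic cation may suffer a hydride shift to a 6-ketone, or the carboxylate may close at C6 to a γ-lactone. The fallback sets out from 29 and separates oxygenation from lactonisation. Ring-closing metathesis with the second-generation Grubbs catalyst RuCl2(=CHPh)(PCy3)(H2IMes) first gives the tricyclic diene acid F4. Dihydroxylation of its styrene-type 6,7-alkene with catalytic OsO4 and N-methylmorpholine N-oxide, from the α face opposite the C20 carboxyl group, gives the 6α,7α-diol acid F5. Catalytic camphorsulfonic acid in CH2Cl2 then ionises the C7 alcohol, which is benzylic to an arene with ortho and para methoxy groups. The C20 acid can capture the cation only from the β face, which gives the lactone with inversion at C7 and an untouched 6α-hydroxyl, and the route is rejoined at 32.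

Step 11. The hydroboration may not discriminate fully between the ethynyl and vinyl groups, and the catalytic addition to the di-ortho-substituted aldehyde may proceed with low enantioselectivity. The fallback sets out from 10 and 19 and sets C7 by reagent-controlled ketone reduction. Enyne 19 is deprotonated with n-BuLi to the lithium acetylide F6, which adds to aldehyde 10 to give the propargylic alcohol F7 as a mixture of C7 epimers. Oxidation with MnO2 gives the ynone F8. Reduction with BH3·S(CH3)2 and (R)-2-methyl-CBS-oxazaborolidine, in which the twisted 2,6-disubstituted aryl group acts as the large and the linear alkynyl group as the small substituent, should give the (S)-propargylic alcohol F9. Hydroxyl-directed trans-hydroalumination with NaAlH2(OCH2CH2OCH3)2 gives the (S,E)-allylic alcohol F10. Alkoxide-directed lateral lithiation of the ortho methyl group with n-BuLi/TMEDA gives the dilithio species F11, and carboxylation with CO2 gives the hydroxy acid F12. Carbodiimide lactonisation (EDC·HCl, DMAP) under non-acidic conditions rejoins the route at 23.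

Further compounds
F1 | step 13 | trimethylsilyl ketene acetal of 23 | CC(C)c1c(OC)c(OC)c2c(c1OC)[C@@H](OC(O[Si](C)(C)C)=C2)/C=C/[C@@](C)(CO[Si](C)(C)C(C)(C)C)C=C
F2 | step 13 | trimethylsilyl ester of F3 | CC(C)c1c(OC)c(OC)c2c(c1OC)C=C[C@@H]([C@@](C)(CO[Si](C)(C)C(C)(C)C)C=C)[C@H]2C(=O)O[Si](C)(C)C
F3 | step 13 | (1R,2R)-2-[(2S)-1-{[tert-butyl(dimethyl)silyl]oxy}-2-methylbut-3-en-2-yl]-5,7,8-trimethoxy-6-(propan-2-yl)-1,2-dihydronaphthalene-1-carboxylic acid | CC(C)c1c(OC)c(OC)c2c(c1OC)C=C[C@@H]([C@@](C)(CO[Si](C)(C)C(C)(C)C)C=C)[C@H]2C(=O)O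
F4 | step 14 | 19-(tert-butyldimethylsilyloxy)-11,12,14-trimethoxyabieta-2,6,8,11,13-pentaen-20-oic acid | CC(C)c1c(OC)c(OC)c2c(c1OC)C=C[C@H]1[C@@](C)(CO[Si](C)(C)C(C)(C)C)C=CC[C@]21C(=O)O
F5 | step 14 | 19-(tert-butyldimethylsilyloxy)-6α,7α-dihydroxy-11,12,14-trimethoxyabieta-2,8,11,13-tetraen-20-oic acid | CC(C)c1c(OC)c(OC)c2c(c1OC)[C@H](O)[C@H](O)[C@H]1[C@@](C)(CO[Si](C)(C)C(C)(C)C)C=CC[C@]21C(=O)O
F6 | step 11 | lithium acetylide of 19 | [Li]C#C[C@@](C)(CO[Si](C)(C)C(C)(C)C)C=C
F7 | step 11 | propargylic alcohol from 10 and F6 (both C7 epimers) | CC(C)c1c(OC)c(OC)c(C)c(c1OC)C(O)C#C[C@@](C)(CO[Si](C)(C)C(C)(C)C)C=C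
F8 | step 11 | aryl alkynyl ketone | CC(C)c1c(OC)c(OC)c(C)c(c1OC)C(=O)C#C[C@@](C)(CO[Si](C)(C)C(C)(C)C)C=C
F9 | step 11 | (S)-propargylic alcohol | CC(C)c1c(OC)c(OC)c(C)c(c1OC)[C@@H](O)C#C[C@@](C)(CO[Si](C)(C)C(C)(C)C)C=C
F10 | step 11 | (S,E)-allylic alcohol | CC(C)c1c(OC)c(OC)c(C)c(c1OC)[C@@H](O)/C=C/[C@@](C)(CO[Si](C)(C)C(C)(C)C)C=C
F11 | step 11 | dilithio species of F10 (alkoxide and benzylic lithium) | CC(C)c1c(OC)c(OC)c(C[Li])c(c1OC)[C@@H](O[Li])/C=C/[C@@](C)(CO[Si](C)(C)C(C)(C)C)C=C
F12 | step 11 | (S,E)-hydroxy acid | CC(C)c1c(OC)c(OC)c(CC(=O)O)c(c1OC)[C@@H](O)/C=C/[C@@](C)(CO[Si](C)(C)C(C)(C)C)C=C
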